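**Retrosynthetic overview**
- The C-6 side-chain bond of the benzoxepine half is cut by an intermolecular aldol reaction: the α′-lithium enolate of a bicyclic benzoxepinone enone plus a hydroazulenyl-acetaldehyde. Dehydration, conjugate reduction, equatorial methyl addition and desilylation finish the target.
- Left half: (E)-geranylacetone, Shi bis-epoxidation, then one epoxide-opening cascade terminated by an enol silane; the oxepane forms first, the cyclohexanone second. A Saegusa enone then leaves C-6 as the only enolizable α′-site.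
- Right half: (R)-limonene supplies C-3a; a gem-dimethyl ester is built on the isopropenyl group, and ozonolysis/aldol condensation gives the cyclopentene (first ring).
- Epoxidation/reductive opening sets the tertiary carbinol C-1 and hydroboration sets C-8a; ring-closing metathesis then closes the cycloheptenone (second ring).
- Allyl addition/oxidative 1,3-transposition installs the tetrasubstituted enone and the two-carbon arm; Luche reduction sets C-7.

Assumption: (E)-geranylacetone (≥96% E) and (R)-(+)-limonene are bought isomerically pure; locants follow 1-benzoxepine numbering (left half) and azulene numbering (right half); TBS = tert-butyldimethylsilyl, TES = triethylsilyl. The route is a paper design; nothing has been run.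

**Left half**

Step 1
Reactants: 1 (5E)-6,10-dimethylundeca-5,9-dien-2-one
Product: 2 4-[(2R,3R)-3-{2-[(2R)-3,3-dimethyloxiran-2-yl]ethyl}-3-methyloxiran-2-yl]butan-2-one
Conditions: D-fructose-derived Shi ketone (0.6 equiv), KHSO5 (as 2KHSO5·KHSO4·K2SO4), K2CO3, Bu4NHSO4, MeCN/CH2(OMe)2, aq Na2B4O7 buffer (pH 10.5), 0 °C
Reagents that add atoms: potassium peroxymonosulfate [K+].[O-]S(=O)(=O)OO
Why: Shi asymmetric epoxidation; the chiral dioxirane attacks both trisubstituted alkenes through the spiro transition state from the same face, giving the all-R bis-epoxide.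

Step 2
Reactants: 2 4-[(2R,3R)-3-{2-[(2R)-3,3-dimethyloxiran-2-yl]ethyl}-3-methyloxiran-2-yl]butan-2-one
Product: 3 tert-butyl({4-[(2R,3R)-3-{2-[(2R)-3,3-dimethyloxiran-2-yl]ethyl}-3-methyloxiran-2-yl]but-1-en-2-yl}oxy)dimethylsilane
Conditions: LiN(iPr)2 (1.1 equiv), THF, −78 °C; then tBuMe2SiCl, DMPU, −78 → −20 °C
Reagents that add atoms: tert-butyldimethylsilyl chloride CC(C)(C)[Si](C)(C)Cl
Why: kinetic deprotonation of the methyl ketone at CH3 and O-silylation (silyl enol ether formation) give the terminal enol silane; the epoxides are inert to the hindered amide at −78 °C.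

Step 3
Reactants: 3 tert-butyl({4-[(2R,3R)-3-{2-[(2R)-3,3-dimethyloxiran-2-yl]ethyl}-3-methyloxiran-2-yl]but-1-en-2-yl}oxy)dimethylsilane
Product: 4 (3R,5aR,9aR)-3-(TBSO)-2,2,5a-trimethyloctahydro-1-benzoxepin-7(2H)-one
Conditions: tBuMe2SiOTf (1.1 equiv), 2,6-di-tert-butyl-4-methylpyridine, CH2Cl2, −78 °C; aq NaHCO3
Reagents that add atoms: tert-butyldimethylsilyl trifluoromethanesulfonate CC(C)(C)[Si](C)(C)OS(=O)(=O)C(F)(F)F
Why: epoxide-opening cascade (tandem oxa-/carbacyclization): the silylated terminal epoxide is opened at its tertiary carbon by the internal epoxide oxygen (retention at C-3), and the epoxonium ion is opened anti at its tertiary carbon by the enol silane (inversion at C-5a, retention at C-9a), giving the trans-fused oxepane–cyclohexanone.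

Step 4
Reactants: 4 (3R,5aR,9aR)-3-(TBSO)-2,2,5a-trimethyloctahydro-1-benzoxepin-7(2H)-one
Product: 6 (3R,5aR,9aR)-3-(TBSO)-2,2,5a-trimethyl-3,4,5,5a,6,9a-hexahydro-1-benzoxepin-7(2H)-one, via silyl enol ether 5 (not isolated)
Conditions: LiN(iPr)2, Me3SiCl, THF, −78 °C; then Pd(OAc)2 (1.05 equiv), MeCN, 25 °C
Reagents that add atoms: none
Why: Saegusa–Ito dehydrogenation; kinetic enolization goes to C-8 (C-6 is neopentyl) and only that side has a β-hydrogen, so the C-8/C-9 enone forms and C-6 becomes the sole α′-position.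

**Right half**

Step 5
Reactants: 7 (4R)-1-methyl-4-(prop-1-en-2-yl)cyclohex-1-ene
Product: 9 2-[(1R)-4-methylcyclohex-3-en-1-yl]propan-1-ol (C-2 epimers), via alkylborane 8 (not isolated)
Conditions: 9-BBN, THF, 0 → 25 °C; then NaOH, H2O2, H2O, 0 → 40 °C
Reagents that add atoms: hydrogen peroxide OO
Why: anti-Markovnikov hydroboration–oxidation; 9-BBN takes only the unhindered 1,1-disubstituted alkene, the ring stereocentre is untouched and the new C-2 mixture is erased in step 8.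

Step 6
Reactants: 9 2-[(1R)-4-methylcyclohex-3-en-1-yl]propan-1-ol (C-2 epimers)
Product: 10 2-[(1R)-4-methylcyclohex-3-en-1-yl]propanoic acid (C-2 epimers)
Conditions: TEMPO (0.2 equiv), PhI(OAc)2 (2.2 equiv), MeCN/H2O (1:1), 25 °C
Reagents that add atoms: water O
Why: oxoammonium (TEMPO) oxidation takes the primary alcohol through the aldehyde hydrate to the acid without touching the trisubstituted alkene.

Step 7
Reactants: 10 2-[(1R)-4-methylcyclohex-3-en-1-yl]propanoic acid (C-2 epimers)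
Product: 11 methyl 2-[(1R)-4-methylcyclohex-3-en-1-yl]propanoate (C-2 epimers)
Conditions: MeI, K2CO3, DMF, 25 °C
Reagents that add atoms: iodomethane CI
Why: SN2 O-alkylation of the carboxylate (esterification) under non-acidic conditions.

Step 8
Reactants: 11 methyl 2-[(1R)-4-methylcyclohex-3-en-1-yl]propanoate (C-2 epimers)
Product: 12 methyl 2-methyl-2-[(1R)-4-methylcyclohex-3-en-1-yl]propanoate
Conditions: LiN(iPr)2, THF, −78 °C; MeI, −78 → 0 °C
Reagents that add atoms: iodomethane CI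
Why: ester enolate alkylation builds the quaternary gem-dimethyl carbon (future C-4) and removes the C-2 stereocentre.

Step 9
Reactants: 12 methyl 2-methyl-2-[(1R)-4-methylcyclohex-3-en-1-yl]propanoate
Product: 14 methyl (3R)-2,2-dimethyl-6-oxo-3-(2-oxoethyl)heptanoate, via ozonide 13 (not isolated)
Conditions: O3, CH2Cl2, −78 °C; then Me2S, −78 → 25 °C
Reagents that add atoms: ozone [O-][O+]=O
Why: ozonolysis with reductive work-up cleaves the only alkene to the keto aldehyde; the stereocentre is not involved.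

Step 10
Reactants: 14 methyl (3R)-2,2-dimethyl-6-oxo-3-(2-oxoethyl)heptanoate
Product: 15 methyl 2-[(1R)-2-formyl-3-methylcyclopent-2-en-1-yl]-2-methylpropanoate
Conditions: piperidine (0.3 equiv), AcOH (0.3 equiv), toluene, 80 °C
Reagents that add atoms: none
Why: intramolecular aldol condensation through the aldehyde enamine (5-enolexo attack on the methyl ketone, then dehydration) gives the cyclopentene carbaldehyde.

Step 11
Reactants: 15 methyl 2-[(1R)-2-formyl-3-methylcyclopent-2-en-1-yl]-2-methylpropanoate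
Product: 16 methyl 2-[(1R)-2-(hydroxymethyl)-3-methylcyclopent-2-en-1-yl]-2-methylpropanoate
Conditions: NaBH4, CeCl3·7H2O, MeOH, −40 → 0 °C
Reagents that add atoms: none
Why: Luche 1,2-reduction of the enal; the hindered ester is inert and the cold, short reaction avoids δ-lactonization.

Step 12
Reactants: 16 methyl 2-[(1R)-2-(hydroxymethyl)-3-methylcyclopent-2-en-1-yl]-2-methylpropanoate
Product: 17 methyl 2-[(1R,2S,5R)-1-(hydroxymethyl)-5-methyl-6-oxabicyclo[3.1.0]hexan-2-yl]-2-methylpropanoate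
Conditions: mCPBA, NaHCO3, CH2Cl2, 0 °C
Reagents that add atoms: 3-chloroperoxybenzoic acid OOC(=O)c1cccc(Cl)c1
Why: Prilezhaev epoxidation of the tetrasubstituted alkene anti to the bulky C(CH3)2CO2Me group on the adjacent carbon fixes the oxygen face of the future C-1 carbinol.

Step 13
Reactants: 17 methyl 2-[(1R,2S,5R)-1-(hydroxymethyl)-5-methyl-6-oxabicyclo[3.1.0]hexan-2-yl]-2-methylpropanoate
Product: 18 methyl 2-[(1S,2S,5R)-1-(iodomethyl)-5-methyl-6-oxabicyclo[3.1.0]hexan-2-yl]-2-methylpropanoate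
Conditions: I2, PPh3, imidazole, CH2Cl2, 0 → 25 °C
Reagents that add atoms: iodine II
Why: Appel-type iodination of the primary alcohol under neutral conditions leaves the epoxide intact (the descriptor change is a priority change only).

Step 14
Reactants: 18 methyl 2-[(1S,2S,5R)-1-(iodomethyl)-5-methyl-6-oxabicyclo[3.1.0]hexan-2-yl]-2-methylpropanoate
Product: 19 methyl 2-[(1R,3R)-3-hydroxy-3-methyl-2-methylidenecyclopentyl]-2-methylpropanoate
Conditions: Zn dust, EtOH, 70 °C; aq NH4Cl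
Reagents that add atoms: none
Why: reductive elimination (zinc insertion into C–I, then β-elimination of the epoxide oxygen) gives the transposed tertiary allylic alcohol with the carbinol C–O bond, and so its configuration, retained.

Step 15
Reactants: 19 methyl 2-[(1R,3R)-3-hydroxy-3-methyl-2-methylidenecyclopentyl]-2-methylpropanoate
Product: 21 methyl 2-[(1R,2R,3R)-3-hydroxy-3-methyl-2-(prop-2-en-1-yl)cyclopentyl]-2-methylpropanoate, via alkylborane 20 (not isolated)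
Conditions: 9-BBN (2.5 equiv), THF, 0 → 50 °C; then CH2=CHBr, PdCl2(dppf) (5 mol%), K3PO4 (3 M aq), DMF, 50 °C
Reagents that add atoms: vinyl bromide C=CBr
Why: hydroboration then B-alkyl Suzuki–Miyaura coupling; the borane approaches the methylidene from the hydroxyl face, away from the quaternary side chain and the carbinol methyl, so H lands syn to OH and the new allyl group is cis to the side chain (2R).

Step 16
Reactants: 21 methyl 2-[(1R,2R,3R)-3-hydroxy-3-methyl-2-(prop-2-en-1-yl)cyclopentyl]-2-methylpropanoate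
Product: 22 (1R,2R,3R)-3-(1-hydroxy-2-methylpropan-2-yl)-1-methyl-2-(prop-2-en-1-yl)cyclopentan-1-ol
Conditions: iBu2AlH (3.5 equiv), CH2Cl2, −78 → 0 °C; aq potassium sodium tartrate
Reagents that add atoms: none
Why: aluminium hydride reduction of the hindered ester to the neopentyl alcohol.

Step 17
Reactants: 22 (1R,2R,3R)-3-(1-hydroxy-2-methylpropan-2-yl)-1-methyl-2-(prop-2-en-1-yl)cyclopentan-1-ol
Product: 23 2-[(1R,2R,3R)-3-hydroxy-3-methyl-2-(prop-2-en-1-yl)cyclopentyl]-2-methylpropanal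
Conditions: Dess–Martin periodinane, NaHCO3, CH2Cl2, 0 → 25 °C
Reagents that add atoms: none
Why: Dess–Martin oxidation of the primary alcohol to a non-enolizable aldehyde; the tertiary alcohol cannot be oxidized and is trans to the side chain, so no lactol forms.

Step 18
Reactants: 23 2-[(1R,2R,3R)-3-hydroxy-3-methyl-2-(prop-2-en-1-yl)cyclopentyl]-2-methylpropanal
Product: 24 (1R,2R,3R)-3-(3-hydroxy-2,4-dimethylpent-4-en-2-yl)-1-methyl-2-(prop-2-en-1-yl)cyclopentan-1-ol (carbinol epimers)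
Conditions: CH2=C(CH3)MgBr (3 equiv), THF, −78 → 0 °C; aq NH4Cl
Reagents that add atoms: isopropenylmagnesium bromide CC(=C)[Mg]Br
Why: Grignard 1,2-addition to the aldehyde (one equivalent is spent on the tertiary OH); the new carbinol centre is oxidized away in step 19.

Step 19
Reactants: 24 (1R,2R,3R)-3-(3-hydroxy-2,4-dimethylpent-4-en-2-yl)-1-methyl-2-(prop-2-en-1-yl)cyclopentan-1-ol (carbinol epimers)
Product: 25 4-[(1R,2R,3R)-3-hydroxy-3-methyl-2-(prop-2-en-1-yl)cyclopentyl]-2,4-dimethylpent-1-en-3-one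
Conditions: Dess–Martin periodinane, NaHCO3, CH2Cl2, 0 °C
Reagents that add atoms: none
Why: Dess–Martin oxidation of the secondary allylic alcohol gives the isopropenyl ketone, which cannot enolize toward the quaternary carbon.

Step 20
Reactants: 25 4-[(1R,2R,3R)-3-hydroxy-3-methyl-2-(prop-2-en-1-yl)cyclopentyl]-2,4-dimethylpent-1-en-3-one
Product: 26 (1R,3aR,8aR)-1-hydroxy-1,4,4,6-tetramethyl-2,3,3a,4,8,8a-hexahydroazulen-5(1H)-one
Conditions: RuCl2(H2IMes)(PCy3)(=CHPh) (second-generation Grubbs catalyst, 5 mol%), toluene (5 mM), 80 °C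
Reagents that add atoms: none
Why: ring-closing metathesis between the terminal alkene and the 1,1-disubstituted enone alkene closes the seven-membered ring as a trisubstituted enone; the cis side chains give the cis ring fusion.

Step 21
Reactants: 26 (1R,3aR,8aR)-1-hydroxy-1,4,4,6-tetramethyl-2,3,3a,4,8,8a-hexahydroazulen-5(1H)-one
Product: 27 (1R,3aR,8aR)-1,4,4,6-tetramethyl-5-(prop-2-en-1-yl)-1,2,3,3a,4,5,8,8a-octahydroazulene-1,5-diol (C-5 epimers)
Conditions: CH2=CHCH2MgBr (3 equiv), THF, −78 °C; aq NH4Cl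
Reagents that add atoms: allylmagnesium bromide C=CC[Mg]Br
Why: allyl Grignard 1,2-addition through its six-membered transition state reaches even this hindered enone carbonyl; the C-5 configuration is lost in step 22.

Step 22
Reactants: 27 (1R,3aR,8aR)-1,4,4,6-tetramethyl-5-(prop-2-en-1-yl)-1,2,3,3a,4,5,8,8a-octahydroazulene-1,5-diol (C-5 epimers)
Product: 28 (1R,3aR,8aR)-1-hydroxy-1,4,4,6-tetramethyl-5-(prop-2-en-1-yl)-2,3,3a,4,8,8a-hexahydroazulen-7(1H)-one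
Conditions: C5H5NH[CrO3Cl] (pyridinium chlorochromate), NaOAc, 4 Å sieves, CH2Cl2, 25 °C
Reagents that add atoms: none
Why: Dauben–Michno oxidative 1,3-transposition ([3,3] shift of the tertiary allylic chromate ester, then oxidation) gives the tetrasubstituted enone with oxygen at C-7; the non-allylic tertiary C-1 alcohol is inert.

Step 23
Reactants: 28 (1R,3aR,8aR)-1-hydroxy-1,4,4,6-tetramethyl-5-(prop-2-en-1-yl)-2,3,3a,4,8,8a-hexahydroazulen-7(1H)-one
Product: 29 (1R,3aR,7S,8aR)-1,4,4,6-tetramethyl-5-(prop-2-en-1-yl)-1,2,3,3a,4,7,8,8a-octahydroazulene-1,7-diol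
Conditions: NaBH4, CeCl3·7H2O, MeOH, −78 °C
Reagents that add atoms: none
Why: Luche 1,2-reduction; hydride enters from the convex face (the side of the ring-fusion hydrogens), because the concave face is shielded by the cyclopentane and its endo methyl, giving the 7S alcohol.

Step 24
Reactants: 29 (1R,3aR,7S,8aR)-1,4,4,6-tetramethyl-5-(prop-2-en-1-yl)-1,2,3,3a,4,7,8,8a-octahydroazulene-1,7-diol
Product: 30 (1R,3aR,7S,8aR)-1,4,4,6-tetramethyl-5-(prop-2-en-1-yl)-1,7-bis(TESO)-1,2,3,3a,4,7,8,8a-octahydroazulene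
Conditions: Et3SiOTf (3 equiv), 2,6-lutidine, CH2Cl2, −78 → 0 °C
Reagents that add atoms: triethylsilyl trifluoromethanesulfonate CC[Si](CC)(CC)OS(=O)(=O)C(F)(F)F
Why: silyl triflate silylation protects both the allylic secondary and the tertiary hydroxyl in one operation.

Step 25
Reactants: 30 (1R,3aR,7S,8aR)-1,4,4,6-tetramethyl-5-(prop-2-en-1-yl)-1,7-bis(TESO)-1,2,3,3a,4,7,8,8a-octahydroazulene
Product: 32 2-[(1R,3aR,7S,8aR)-1,4,4,6-tetramethyl-1,7-bis(TESO)-1,2,3,3a,4,7,8,8a-octahydroazulen-5-yl]acetaldehyde, via diol 31 (not isolated)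
Conditions: OsO4 (2 mol%), NaIO4 (4 equiv), 2,6-lutidine, dioxane/H2O (3:1), 25 °C
Reagents that add atoms: osmium tetroxide O=[Os](=O)(=O)=O; sodium periodate [Na+].[O-]I(=O)(=O)=O
Why: Lemieux–Johnson cleavage; the monosubstituted alkene is dihydroxylated much faster than the hindered tetrasubstituted ring alkene, and the buffered medium keeps the β,γ-unsaturated aldehyde from conjugating.

**Coupling and endgame**

Step 26
Reactants: 6 (3R,5aR,9aR)-3-(TBSO)-2,2,5a-trimethyl-3,4,5,5a,6,9a-hexahydro-1-benzoxepin-7(2H)-one; 32 2-[(1R,3aR,7S,8aR)-1,4,4,6-tetramethyl-1,7-bis(TESO)-1,2,3,3a,4,7,8,8a-octahydroazulen-5-yl]acetaldehyde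
Product: 34 (3R,5aR,9aR)-3-(TBSO)-6-{1-hydroxy-2-[(1R,3aR,7S,8aR)-1,4,4,6-tetramethyl-1,7-bis(TESO)-1,2,3,3a,4,7,8,8a-octahydroazulen-5-yl]ethyl}-2,2,5a-trimethyl-3,4,5,5a,6,9a-hexahydro-1-benzoxepin-7(2H)-one (epimers at C-6 and the carbinol carbon), via lithium enolate 33 (not isolated)
Conditions: 6 (1.15 equiv), LiN(iPr)2 (1.1 equiv), THF, −78 °C, 45 min; then 32, −78 °C, 30 min; AcOH quench at −78 °C
Reagents that add atoms: none
Why: intermolecular aldol addition; kinetic α′-deprotonation of the enone can only occur at C-6, so the cross-conjugated lithium enolate forms regiospecifically and adds to the aldehyde faster than it enolizes it, and both new stereocentres are removed or reset in steps 27 and 28.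

Step 27
Reactants: 34 (3R,5aR,9aR)-3-(TBSO)-6-{1-hydroxy-2-[(1R,3aR,7S,8aR)-1,4,4,6-tetramethyl-1,7-bis(TESO)-1,2,3,3a,4,7,8,8a-octahydroazulen-5-yl]ethyl}-2,2,5a-trimethyl-3,4,5,5a,6,9a-hexahydro-1-benzoxepin-7(2H)-one (epimers at C-6 and the carbinol carbon)
Product: 36 (3R,5aR,6Z,9aR)-3-(TBSO)-2,2,5a-trimethyl-6-{2-[(1R,3aR,7S,8aR)-1,4,4,6-tetramethyl-1,7-bis(TESO)-1,2,3,3a,4,7,8,8a-octahydroazulen-5-yl]ethylidene}-3,4,5,5a,6,9a-hexahydro-1-benzoxepin-7(2H)-one, via mesylate 35 (not isolated)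
Conditions: MsCl (3 equiv), Et3N (6 equiv), DMAP (cat.), CH2Cl2, 0 → 25 °C
Reagents that add atoms: none
Why: mesylation and E1cB elimination with a mild amine base give the alkylidene enone without moving the skipped ring alkene; the Z isomer (chain away from quaternary C-5a) is expected, but either isomer is reduced next.

Step 28
Reactants: 36 (3R,5aR,6Z,9aR)-3-(TBSO)-2,2,5a-trimethyl-6-{2-[(1R,3aR,7S,8aR)-1,4,4,6-tetramethyl-1,7-bis(TESO)-1,2,3,3a,4,7,8,8a-octahydroazulen-5-yl]ethylidene}-3,4,5,5a,6,9a-hexahydro-1-benzoxepin-7(2H)-one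
Product: 37 (3R,5aR,6R,9aR)-3-(TBSO)-2,2,5a-trimethyl-6-{2-[(1R,3aR,7S,8aR)-1,4,4,6-tetramethyl-1,7-bis(TESO)-1,2,3,3a,4,7,8,8a-octahydroazulen-5-yl]ethyl}octahydro-1-benzoxepin-7(2H)-one
Conditions: [(Ph3P)CuH]6 (0.5 equiv), H2O (5 equiv), toluene, 25 °C; then DBU (0.5 equiv), 25 °C, 12 h
Reagents that add atoms: none
Why: copper hydride (Stryker) conjugate reduction saturates both enone C=C bonds and spares the isolated tetrasubstituted alkene; DBU then equilibrates C-6 to the equatorial side chain (6R).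

Step 29
Reactants: 37 (3R,5aR,6R,9aR)-3-(TBSO)-2,2,5a-trimethyl-6-{2-[(1R,3aR,7S,8aR)-1,4,4,6-tetramethyl-1,7-bis(TESO)-1,2,3,3a,4,7,8,8a-octahydroazulen-5-yl]ethyl}octahydro-1-benzoxepin-7(2H)-one
Product: 38 (3R,5aR,6R,7S,9aR)-3-(TBSO)-2,2,5a,7-tetramethyl-6-{2-[(1R,3aR,7S,8aR)-1,4,4,6-tetramethyl-1,7-bis(TESO)-1,2,3,3a,4,7,8,8a-octahydroazulen-5-yl]ethyl}decahydro-1-benzoxepin-7-ol
Conditions: MeLi (4 equiv), CeCl3 (anhydrous, 4 equiv), THF, −78 °C; aq NH4Cl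
Reagents that add atoms: methyllithium [Li]C
Why: organocerium 1,2-addition without enolization; axial attack is blocked by the 1,3-diaxial 5a-methyl, so methyl enters equatorially and the 7-OH ends axial, syn to that methyl (7S).

Step 30
Reactants: 38 (3R,5aR,6R,7S,9aR)-3-(TBSO)-2,2,5a,7-tetramethyl-6-{2-[(1R,3aR,7S,8aR)-1,4,4,6-tetramethyl-1,7-bis(TESO)-1,2,3,3a,4,7,8,8a-octahydroazulen-5-yl]ethyl}decahydro-1-benzoxepin-7-ol
Product: 39 (3R,5aR,6R,7S,9aR)-6-{2-[(1R,3aR,7S,8aR)-1,7-dihydroxy-1,4,4,6-tetramethyl-1,2,3,3a,4,7,8,8a-octahydroazulen-5-yl]ethyl}-2,2,5a,7-tetramethyldecahydro-1-benzoxepine-3,7-diol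
Conditions: Bu4NF (10 equiv), THF, 55 °C
Reagents that add atoms: none
Why: fluoride desilylation removes all three silyl ethers under non-acidic conditions, so the allylic alcohol does not ionize and no stereocentre is touched.

**Compound list**
1 | (5E)-6,10-dimethylundeca-5,9-dien-2-one | CC(=O)CC/C=C(\C)CCC=C(C)C | starting material
2 | 4-[(2R,3R)-3-{2-[(2R)-3,3-dimethyloxiran-2-yl]ethyl}-3-methyloxiran-2-yl]butan-2-one | CC(=O)CC[C@H]1O[C@]1(C)CC[C@H]1OC1(C)C | intermediate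
3 | tert-butyl({4-[(2R,3R)-3-{2-[(2R)-3,3-dimethyloxiran-2-yl]ethyl}-3-methyloxiran-2-yl]but-1-en-2-yl}oxy)dimethylsilane | C=C(O[Si](C)(C)C(C)(C)C)CC[C@H]1O[C@]1(C)CC[C@H]1OC1(C)C | intermediate
4 | (3R,5aR,9aR)-3-(TBSO)-2,2,5a-trimethyloctahydro-1-benzoxepin-7(2H)-one | O=C1C[C@@]2(C)CC[C@@H](O[Si](C)(C)C(C)(C)C)C(C)(C)O[C@@H]2CC1 | intermediate
5 | (3R,5aR,9aR)-3-(TBSO)-2,2,5a-trimethyl-7-(trimethylsilyloxy)-2,3,4,5,5a,6,9,9a-octahydro-1-benzoxepine | C[Si](C)(C)OC1=CC[C@H]2OC(C)(C)[C@H](O[Si](C)(C)C(C)(C)C)CC[C@]2(C)C1 | intermediate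
6 | (3R,5aR,9aR)-3-(TBSO)-2,2,5a-trimethyl-3,4,5,5a,6,9a-hexahydro-1-benzoxepin-7(2H)-one | O=C1C[C@@]2(C)CC[C@@H](O[Si](C)(C)C(C)(C)C)C(C)(C)O[C@@H]2C=C1 | intermediate
7 | (4R)-1-methyl-4-(prop-1-en-2-yl)cyclohex-1-ene, (R)-(+)-limonene | CC1=CC[C@@H](CC1)C(C)=C | starting material
8 | 9-{2-[(1R)-4-methylcyclohex-3-en-1-yl]propyl}-9-borabicyclo[3.3.1]nonane (C-2 epimers) | CC1=CC[C@@H](CC1)C(C)CB1C2CCCC1CCC2 | intermediate
9 | 2-[(1R)-4-methylcyclohex-3-en-1-yl]propan-1-ol (C-2 epimers) | CC1=CC[C@@H](CC1)C(C)CO | intermediate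
10 | 2-[(1R)-4-methylcyclohex-3-en-1-yl]propanoic acid (C-2 epimers) | CC1=CC[C@@H](CC1)C(C)C(=O)O | intermediate
11 | methyl 2-[(1R)-4-methylcyclohex-3-en-1-yl]propanoate (C-2 epimers) | CC1=CC[C@@H](CC1)C(C)C(=O)OC | intermediate
12 | methyl 2-methyl-2-[(1R)-4-methylcyclohex-3-en-1-yl]propanoate | CC1=CC[C@@H](CC1)C(C)(C)C(=O)OC | intermediate
13 | methyl 2-methyl-2-[(4R)-1-methyl-7,8,9-trioxabicyclo[4.2.1]nonan-4-yl]propanoate (ozonide, bridgehead epimers) | CC12CC[C@@H](C(C)(C)C(=O)OC)CC(OO1)O2 | intermediate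
14 | methyl (3R)-2,2-dimethyl-6-oxo-3-(2-oxoethyl)heptanoate | O=CC[C@@H](CCC(C)=O)C(C)(C)C(=O)OC | intermediate
15 | methyl 2-[(1R)-2-formyl-3-methylcyclopent-2-en-1-yl]-2-methylpropanoate | O=CC1=C(C)CC[C@H]1C(C)(C)C(=O)OC | intermediate
16 | methyl 2-[(1R)-2-(hydroxymethyl)-3-methylcyclopent-2-en-1-yl]-2-methylpropanoate | OCC1=C(C)CC[C@H]1C(C)(C)C(=O)OC | intermediate
17 | methyl 2-[(1R,2S,5R)-1-(hydroxymethyl)-5-methyl-6-oxabicyclo[3.1.0]hexan-2-yl]-2-methylpropanoate | OC[C@@]12O[C@]1(C)CC[C@H]2C(C)(C)C(=O)OC | intermediate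
18 | methyl 2-[(1S,2S,5R)-1-(iodomethyl)-5-methyl-6-oxabicyclo[3.1.0]hexan-2-yl]-2-methylpropanoate | IC[C@@]12O[C@]1(C)CC[C@H]2C(C)(C)C(=O)OC | intermediate
19 | methyl 2-[(1R,3R)-3-hydroxy-3-methyl-2-methylidenecyclopentyl]-2-methylpropanoate | C=C1[C@](C)(O)CC[C@H]1C(C)(C)C(=O)OC | intermediate
20 | methyl 2-[(1R,2R,3R)-2-[(9-borabicyclo[3.3.1]nonan-9-yl)methyl]-3-hydroxy-3-methylcyclopentyl]-2-methylpropanoate | C(B1C2CCCC1CCC2)[C@H]1[C@](C)(O)CC[C@H]1C(C)(C)C(=O)OC | intermediate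
21 | methyl 2-[(1R,2R,3R)-3-hydroxy-3-methyl-2-(prop-2-en-1-yl)cyclopentyl]-2-methylpropanoate | C=CC[C@H]1[C@](C)(O)CC[C@H]1C(C)(C)C(=O)OC | intermediate
22 | (1R,2R,3R)-3-(1-hydroxy-2-methylpropan-2-yl)-1-methyl-2-(prop-2-en-1-yl)cyclopentan-1-ol | C=CC[C@H]1[C@](C)(O)CC[C@H]1C(C)(C)CO | intermediate
23 | 2-[(1R,2R,3R)-3-hydroxy-3-methyl-2-(prop-2-en-1-yl)cyclopentyl]-2-methylpropanal | C=CC[C@H]1[C@](C)(O)CC[C@H]1C(C)(C)C=O | intermediate
24 | (1R,2R,3R)-3-(3-hydroxy-2,4-dimethylpent-4-en-2-yl)-1-methyl-2-(prop-2-en-1-yl)cyclopentan-1-ol (carbinol epimers) | C=CC[C@H]1[C@](C)(O)CC[C@H]1C(C)(C)C(O)C(C)=C | intermediate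
25 | 4-[(1R,2R,3R)-3-hydroxy-3-methyl-2-(prop-2-en-1-yl)cyclopentyl]-2,4-dimethylpent-1-en-3-one | C=CC[C@H]1[C@](C)(O)CC[C@H]1C(C)(C)C(=O)C(C)=C | intermediate
26 | (1R,3aR,8aR)-1-hydroxy-1,4,4,6-tetramethyl-2,3,3a,4,8,8a-hexahydroazulen-5(1H)-one | CC1=CC[C@H]2[C@](C)(O)CC[C@H]2C(C)(C)C1=O | intermediate
27 | (1R,3aR,8aR)-1,4,4,6-tetramethyl-5-(prop-2-en-1-yl)-1,2,3,3a,4,5,8,8a-octahydroazulene-1,5-diol (C-5 epimers) | CC1=CC[C@H]2[C@](C)(O)CC[C@H]2C(C)(C)C1(O)CC=C | intermediate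
28 | (1R,3aR,8aR)-1-hydroxy-1,4,4,6-tetramethyl-5-(prop-2-en-1-yl)-2,3,3a,4,8,8a-hexahydroazulen-7(1H)-one | CC1=C(CC=C)C(C)(C)[C@@H]2CC[C@@](C)(O)[C@@H]2CC1=O | intermediate
29 | (1R,3aR,7S,8aR)-1,4,4,6-tetramethyl-5-(prop-2-en-1-yl)-1,2,3,3a,4,7,8,8a-octahydroazulene-1,7-diol | CC1=C(CC=C)C(C)(C)[C@@H]2CC[C@@](C)(O)[C@@H]2C[C@@H]1O | intermediate
30 | (1R,3aR,7S,8aR)-1,4,4,6-tetramethyl-5-(prop-2-en-1-yl)-1,7-bis(TESO)-1,2,3,3a,4,7,8,8a-octahydroazulene | CC1=C(CC=C)C(C)(C)[C@@H]2CC[C@@](C)(O[Si](CC)(CC)CC)[C@@H]2C[C@@H]1O[Si](CC)(CC)CC | intermediate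
31 | 3-[(1R,3aR,7S,8aR)-1,4,4,6-tetramethyl-1,7-bis(TESO)-1,2,3,3a,4,7,8,8a-octahydroazulen-5-yl]propane-1,2-diol (C-2 epimers) | CC1=C(CC(O)CO)C(C)(C)[C@@H]2CC[C@@](C)(O[Si](CC)(CC)CC)[C@@H]2C[C@@H]1O[Si](CC)(CC)CC | intermediate
32 | 2-[(1R,3aR,7S,8aR)-1,4,4,6-tetramethyl-1,7-bis(TESO)-1,2,3,3a,4,7,8,8a-octahydroazulen-5-yl]acetaldehyde | CC1=C(CC=O)C(C)(C)[C@@H]2CC[C@@](C)(O[Si](CC)(CC)CC)[C@@H]2C[C@@H]1O[Si](CC)(CC)CC | intermediate
33 | lithium (3R,5aR,9aR)-3-(TBSO)-2,2,5a-trimethyl-2,3,4,5,5a,9a-hexahydro-1-benzoxepin-7-olate | [Li+].[O-]C1=C[C@@]2(C)CC[C@@H](O[Si](C)(C)C(C)(C)C)C(C)(C)O[C@@H]2C=C1 | intermediate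
34 | (3R,5aR,9aR)-3-(TBSO)-6-{1-hydroxy-2-[(1R,3aR,7S,8aR)-1,4,4,6-tetramethyl-1,7-bis(TESO)-1,2,3,3a,4,7,8,8a-octahydroazulen-5-yl]ethyl}-2,2,5a-trimethyl-3,4,5,5a,6,9a-hexahydro-1-benzoxepin-7(2H)-one (epimers at C-6 and the carbinol carbon) | CC1=C(CC(O)C2[C@@]3(C)CC[C@@H](O[Si](C)(C)C(C)(C)C)C(C)(C)O[C@@H]3C=CC2=O)C(C)(C)[C@@H]2CC[C@@](C)(O[Si](CC)(CC)CC)[C@@H]2C[C@@H]1O[Si](CC)(CC)CC | intermediate
35 | methanesulfonate of 34 at the side-chain carbinol | CC1=C(CC(OS(C)(=O)=O)C2[C@@]3(C)CC[C@@H](O[Si](C)(C)C(C)(C)C)C(C)(C)O[C@@H]3C=CC2=O)C(C)(C)[C@@H]2CC[C@@](C)(O[Si](CC)(CC)CC)[C@@H]2C[C@@H]1O[Si](CC)(CC)CC | intermediate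
36 | (3R,5aR,6Z,9aR)-3-(TBSO)-2,2,5a-trimethyl-6-{2-[(1R,3aR,7S,8aR)-1,4,4,6-tetramethyl-1,7-bis(TESO)-1,2,3,3a,4,7,8,8a-octahydroazulen-5-yl]ethylidene}-3,4,5,5a,6,9a-hexahydro-1-benzoxepin-7(2H)-one | CC1=C(C/C=C2/[C@@]3(C)CC[C@@H](O[Si](C)(C)C(C)(C)C)C(C)(C)O[C@@H]3C=CC2=O)C(C)(C)[C@@H]2CC[C@@](C)(O[Si](CC)(CC)CC)[C@@H]2C[C@@H]1O[Si](CC)(CC)CC | intermediate
37 | (3R,5aR,6R,9aR)-3-(TBSO)-2,2,5a-trimethyl-6-{2-[(1R,3aR,7S,8aR)-1,4,4,6-tetramethyl-1,7-bis(TESO)-1,2,3,3a,4,7,8,8a-octahydroazulen-5-yl]ethyl}octahydro-1-benzoxepin-7(2H)-one | CC1=C(CC[C@@H]2[C@@]3(C)CC[C@@H](O[Si](C)(C)C(C)(C)C)C(C)(C)O[C@@H]3CCC2=O)C(C)(C)[C@@H]2CC[C@@](C)(O[Si](CC)(CC)CC)[C@@H]2C[C@@H]1O[Si](CC)(CC)CC | intermediate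
38 | (3R,5aR,6R,7S,9aR)-3-(TBSO)-2,2,5a,7-tetramethyl-6-{2-[(1R,3aR,7S,8aR)-1,4,4,6-tetramethyl-1,7-bis(TESO)-1,2,3,3a,4,7,8,8a-octahydroazulen-5-yl]ethyl}decahydro-1-benzoxepin-7-ol | CC1=C(CC[C@@H]2[C@@]3(C)CC[C@@H](O[Si](C)(C)C(C)(C)C)C(C)(C)O[C@@H]3CC[C@]2(C)O)C(C)(C)[C@@H]2CC[C@@](C)(O[Si](CC)(CC)CC)[C@@H]2C[C@@H]1O[Si](CC)(CC)CC | intermediate
39 | (3R,5aR,6R,7S,9aR)-6-{2-[(1R,3aR,7S,8aR)-1,7-dihydroxy-1,4,4,6-tetramethyl-1,2,3,3a,4,7,8,8a-octahydroazulen-5-yl]ethyl}-2,2,5a,7-tetramethyldecahydro-1-benzoxepine-3,7-diol | CC1=C(CC[C@@H]2[C@@]3(C)CC[C@@H](O)C(C)(C)O[C@@H]3CC[C@]2(C)O)C(C)(C)[C@@H]2CC[C@@](C)(O)[C@@H]2C[C@@H]1O | target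

**Totals**
Total step count: 30. Longest linear sequence: 26 steps (steps 5–25 from limonene, then steps 26–30).

**Three steps most likely to fail**

Step 3 (epoxide-opening bicyclization). The enol silane may be too weak a terminator, or the epoxonium ion may be trapped in the exo sense. The fallback sets out from 2 and returns at 4, replacing the terminator by an allylsilane. Ketone 2 is converted with KN(SiMe3)2 and PhNTf2 (THF, −78 °C) into the terminal enol triflate 4-[(2R,3R)-3-{2-[(2R)-3,3-dimethyloxiran-2-yl]ethyl}-3-methyloxiran-2-yl]but-1-en-2-yl trifluoromethanesulfonate F1. Coupling with Me3SiCH2MgCl and Pd(PPh3)4 gives the allylsilane trimethyl{2-methylidene-4-[(2R,3R)-3-{2-[(2R)-3,3-dimethyloxiran-2-yl]ethyl}-3-methyloxiran-2-yl]butyl}silane F2. Its β-silyl-stabilized cyclization under tBuMe2SiOTf and 2,6-di-tert-butyl-4-methylpyridine gives the exocyclic alkene tert-butyl(dimethyl){[(3R,5aR,9aR)-2,2,5a-trimethyl-7-methylidenedecahydro-1-benzoxepin-3-yl]oxy}silane F3. Ozonolysis (O3, then Me2S) converts the methylidene into the ketone 4.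

Step 20 (metathesis onto a hindered, electron-poor 1,1-disubstituted alkene). The fallback sets out from 23 and returns at 26, closing the ring by an aldol condensation instead. EtMgBr adds to aldehyde 23 to give (1R,2R,3R)-3-(3-hydroxy-2-methylpentan-2-yl)-1-methyl-2-(prop-2-en-1-yl)cyclopentan-1-ol F4. Dess–Martin oxidation gives the ethyl ketone 2-[(1R,2R,3R)-3-hydroxy-3-methyl-2-(prop-2-en-1-yl)cyclopentyl]-2-methylpentan-3-one F5. OsO4/NaIO4 cleavage of the allyl group gives the keto aldehyde 2-[(1R,2R,5R)-2-hydroxy-2-methyl-5-(2-methyl-3-oxopentan-2-yl)cyclopentyl]acetaldehyde F6. The ketone can enolize only at its ethyl CH2, so KOH in MeOH closes the seven-membered ring by intramolecular aldol condensation to 26.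

Step 23 (facial selectivity of hydride addition on a flexible seven-membered enone). The fallback sets out from 28 and returns at 29, correcting the centre by inversion. If reduction gives mainly the epimer (1R,3aR,7R,8aR)-1,4,4,6-tetramethyl-5-(prop-2-en-1-yl)-1,2,3,3a,4,7,8,8a-octahydroazulene-1,7-diol F7, a Mitsunobu reaction (4-nitrobenzoic acid, PPh3, diisopropyl azodicarboxylate, toluene) inverts C-7 to give (1R,3aR,7S,8aR)-1-hydroxy-1,4,4,6-tetramethyl-5-(prop-2-en-1-yl)-1,2,3,3a,4,7,8,8a-octahydroazulen-7-yl 4-nitrobenzoate F8. Methanolysis (K2CO3, MeOH) then gives 29.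

**Further compounds**
F1 | step 3 | 4-[(2R,3R)-3-{2-[(2R)-3,3-dimethyloxiran-2-yl]ethyl}-3-methyloxiran-2-yl]but-1-en-2-yl trifluoromethanesulfonate | C=C(OS(=O)(=O)C(F)(F)F)CC[C@H]1O[C@]1(C)CC[C@H]1OC1(C)C
F2 | step 3 | trimethyl{2-methylidene-4-[(2R,3R)-3-{2-[(2R)-3,3-dimethyloxiran-2-yl]ethyl}-3-methyloxiran-2-yl]butyl}silane | C=C(C[Si](C)(C)C)CC[C@H]1O[C@]1(C)CC[C@H]1OC1(C)C
F3 | step 3 | tert-butyl(dimethyl){[(3R,5aR,9aR)-2,2,5a-trimethyl-7-methylidenedecahydro-1-benzoxepin-3-yl]oxy}silane | C=C1C[C@@]2(C)CC[C@@H](O[Si](C)(C)C(C)(C)C)C(C)(C)O[C@@H]2CC1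
F4 | step 20 | (1R,2R,3R)-3-(3-hydroxy-2-methylpentan-2-yl)-1-methyl-2-(prop-2-en-1-yl)cyclopentan-1-ol (carbinol epimers) | C=CC[C@H]1[C@](C)(O)CC[C@H]1C(C)(C)C(O)CC
F5 | step 20 | 2-[(1R,2R,3R)-3-hydroxy-3-methyl-2-(prop-2-en-1-yl)cyclopentyl]-2-methylpentan-3-one | C=CC[C@H]1[C@](C)(O)CC[C@H]1C(C)(C)C(=O)CC
F6 | step 20 | 2-[(1R,2R,5R)-2-hydroxy-2-methyl-5-(2-methyl-3-oxopentan-2-yl)cyclopentyl]acetaldehyde | O=CC[C@H]1[C@](C)(O)CC[C@H]1C(C)(C)C(=O)CC
F7 | step 23 | (1R,3aR,7R,8aR)-1,4,4,6-tetramethyl-5-(prop-2-en-1-yl)-1,2,3,3a,4,7,8,8a-octahydroazulene-1,7-diol | CC1=C(CC=C)C(C)(C)[C@@H]2CC[C@@](C)(O)[C@@H]2C[C@H]1O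
F8 | step 23 | (1R,3aR,7S,8aR)-1-hydroxy-1,4,4,6-tetramethyl-5-(prop-2-en-1-yl)-1,2,3,3a,4,7,8,8a-octahydroazulen-7-yl 4-nitrobenzoate | CC1=C(CC=C)C(C)(C)[C@@H]2CC[C@@](C)(O)[C@@H]2C[C@@H]1OC(=O)c1ccc(cc1)[N+](=O)[O-]
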